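3 figures are asked, the L, Q and D standing after 40 h, and all are shares of one charge of L. So the balance to write is that of L.

- north: L 0.075 M; E 1.2 equiv; run made earlier
- flask: L 0.050 M; E 1.20 equiv; time 40 h

north run (percent of the L charged)

| time / h | L / % | Q / % | D / % |
|---|---|---|---|
| 0.667 | 97.3 | 3.1 | 0 |
| 1.33 | 93.7 | 6.3 | 0.5 |
| 2.50 | 88.6 | 10.2 | 1.3 |
| 4.00 | 82.9 | 14.0 | 2.4 |
| 8.00 | 70.3 | 20.8 | 8.5 |

(scatter of a reading: 0.5 percentage points)

* the L standing at 40 h, as a percentage of the L charged
* the Q standing at 40 h, as a percentage of the L charged
* the D standing at 40 h, as a percentage of the L charged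

- the earlier runs were read with a standard deviation of 0.5 percentage points

The balance gap (mass-balance deficit), the share of the L charged that stands neither as L nor as Q nor as D, reads 0.4 points at the last north reading, 8.00 h. A sum of three readings carries a scatter of 0.87 points, so the north gap is smaller than that scatter and the north balance closes within it. But the north run stopped with 70.3% of L standing. Taking the steps as second order, concentration times time is the clock, and the flask runs 3.33 times further on it. So the closed balance covers the early stretch, and the reckoning here commits to one test: at 40 h, a gap beyond that scatter points to a species not read.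

The forecast gives 46% L, 25% Q and 29% D, a sum of 100%. Its ground is “Taking L + E → Q and Q + E → D, both second order, the north run fits well”.

The flask gives 40.4% L, 23.5% Q and 24.1% D.

    L + D → Z (k = 1.20 × 10⁻⁴ L mol⁻¹ s⁻¹)
    L + E → Q + G (k = 1.60 × 10⁻⁴ L mol⁻¹ s⁻¹)
    E + Q → D + G (k = 3.30 × 10⁻⁴ L mol⁻¹ s⁻¹)

The flask's gap is 12 points, against 0.4 points in the north run, and Z stands in the flask at 12.0%, each Z counting as two since it holds one L and one D. So 6.00% of the L charged went by that step as L, and the forecast's L stands 5.6 points too high. The flask with 2.00 equiv of E gives 20.1% L, 16.8% Q and 46.9% D, so its gap is 16 points, with Z there at 16.1%.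

(The data are calculated with constants of no real substance, noise included.)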